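**Retrosynthetic overview**

1. The target is a 3-formyl-5-isovalerylphloroglucinol whose ring oxygen (on C2) and benzylic CH2 (on C6) both sit endo on a (1R,2S,4R,6S)-bornane and close an oxepine. The late steps (CHO to isobutyl ketone, O-demethylation, ring formylation) lead back to aldehyde 7.
2. Key disconnection of 7: the C1–C7 bond of the bornane, together with C2–O and C6–CH2Ar. The C1–C7 bond lies anti to the endo C2–O bond and the CH2Ar on C6 is cis (endo) to that oxygen, which is the pattern a Wagner–Meerwein shift leaves behind. Moving C7 back from C1 to C2 re-forms the cyclobutane of a 2-pinanyl cation, that is (1R,5R)-α-pinene alkylated at C3 by o-quinone methide 5.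
3. The cyclobutane of α-pinene (bond C2–C7 in bornane numbering) is a temporary ring that is absent from the target. Its strain drives C1–C7 bond formation and its geometry sets C1, C2 and C6; C4 comes from the chiral pool.
4. Ring order: the arene is bought; then one operation closes the bicyclo[2.2.1]heptane (its two cyclopentane rings, through the C1–C7 bond) and the oxepine (through C2–O).
5. Arene regiocontrol: in 4-hydroxy-2,6-dimethoxybenzaldehyde only one free OH can flank the benzylic carbon, the CHO is the latent isovaleryl group, and the last free ring CH takes the formyl group.

Key step: step 2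

Remark: bornane numbering is used for the terpene part (C1 methyl-bearing bridgehead, C2 oxygen-bearing carbon, C4 other bridgehead, C6 CH2Ar-bearing carbon, C7 the CMe2 bridge). Commercial (+)-α-pinene of at least 97% ee is assumed, and the ee of the product should follow it.

**Route**

Step 1
Reactants: 1 4-hydroxy-2,6-dimethoxybenzaldehyde
Product: 3 4-hydroxy-3-(hydroxymethyl)-2,6-dimethoxybenzaldehyde, via benzodioxaborin 2 (not isolated)
Conditions: PhB(OH)2 (1.1 equiv), (CH2O)n (3 equiv), EtCO2H (0.3 equiv), PhMe, reflux, Dean–Stark; then pinacol (1.5 equiv), THF, rt
Reagents that add atoms: formaldehyde (as paraformaldehyde), C=O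
Why: Boronate-templated ortho-hydroxymethylation of a phenol: the aryl phenylboronate should deliver formaldehyde to the ortho carbon through a six-membered transition state, the two ortho positions of 1 are equivalent, closure to the cyclic boronate 2 prevents a second addition, and transesterification with pinacol frees salicyl alcohol 3; no stereocentre is formed.

Step 2
Reactants: 3 4-hydroxy-3-(hydroxymethyl)-2,6-dimethoxybenzaldehyde; 4 (1R,5R)-(+)-α-pinene
Product: 7 bornane-fused benzoxepine aldehyde [2-endo-O and 6-endo-CH2 of (1R,2S,4R,6S)-bornane joined to C4 and C3 of 2,6-dimethoxybenzaldehyde], via o-quinone methide 5 (not isolated), via pinane-fused chroman 6 (not isolated)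
Conditions: 4 (3 equiv), TfOH (10 mol %), CH2Cl2–(CF3)2CHOH 9:1, −40 → 0 °C, slow addition of 3
Reagents that add atoms: none
Why: Proposed new method: acid converts salicyl alcohol 3 into o-quinone methide 5 (reacting as its O-protonated 2-hydroxybenzyl cation), which should alkylate C3 of α-pinene on the face anti to the CMe2 bridge to give the tertiary 2-pinanyl cation; this either collapses reversibly to the cis-fused chroman 6 (a tertiary aryl ether that the same acid re-ionises) or directly undergoes a Wagner–Meerwein 1,2-shift of the CMe2 carbon from the bridgehead to the cationic carbon, and the 2-bornyl cation so formed is trapped by the tethered phenol oxygen. Closest known reaction types: the hetero-Diels–Alder addition of o-quinone methides to α-pinene, which stops at chromans such as 6, and the acid-mediated conversion of α-pinene into bornyl chloride or bornyl esters; their union in one flask with an internal oxygen nucleophile is the untested part. Ring closures: the 1,2-shift makes the C1–C7 bond and with it closes the two cyclopentane rings of the bicyclo[2.2.1]heptane (cationic ring expansion paid for by opening the cyclobutane), and the oxepine closes by 7-membered C2–O bond formation through cation capture. Stereocentres: C6 by attack anti to the gem-dimethyl bridge, C1 by the suprafacial shift within the rigid bicycle, C2 by capture anti to the migrating carbon (endo), C4 unchanged from (1R,5R)-α-pinene. Selectivity needed: migration of the CMe2 bridge (bornyl) and not of the CH2 bridge (fenchyl) or cyclobutane fragmentation to a p-menthenyl cation, and ring closure through one defined oxygen; the endo CH2Ar tether can reach only the carbon face anti to the CMe2 bridge, the fenchyl and p-menthenyl cations have no oxygen within reach (an eight-membered ring would be needed) and can return, and only one free OH flanks the benzylic carbon of 3.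

Step 3
Reactants: 7 bornane-fused benzoxepine aldehyde
Product: 8 carbinol [7 with CH(OH)CH2CH(CH3)2 in place of CHO; both epimers at the carbinol carbon]
Conditions: i-BuMgBr (2 equiv), LaCl3·2LiCl (1 equiv), THF, 0 °C; then H2O
Reagents that add atoms: isobutylmagnesium bromide, CC(C)C[Mg]Br
Why: Grignard 1,2-addition to the aryl aldehyde, with LaCl3·2LiCl to suppress β-hydride reduction by the isobutyl reagent; the new carbinol centre is formed without control and is removed in step 4.

Step 4
Reactants: 8 carbinol
Product: 9 aryl isobutyl ketone dimethyl ether
Conditions: (n-Pr4N)RuO4 (5 mol %), N-methylmorpholine N-oxide (1.5 equiv), CH2Cl2, rt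
Reagents that add atoms: none
Why: Perruthenate-catalysed (Ley–Griffith) oxidation of a secondary benzylic alcohol under neutral conditions, which avoids ionising the electron-rich benzylic carbinol and erases the uncontrolled centre.

Step 5
Reactants: 9 aryl isobutyl ketone dimethyl ether
Product: 10 bis-phenol (9 with both OMe groups as OH)
Conditions: BCl3 (5 equiv), CH2Cl2, −78 → 0 °C; then H2O
Reagents that add atoms: none
Why: Chelation-assisted Lewis-acid O-demethylation: BCl3 bound to the ketone oxygen should cleave both flanking methyl ethers by chloride attack on methyl, while the ring ether is para to the ketone, not chelated, and its endo-bornyl carbon resists both SN2 attack and ionisation; no stereocentre is touched.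

Step 6
Reactants: 10 bis-phenol
Product: 11 CNP0246493.1 (target)
Conditions: Cl2CHOMe (1.5 equiv), TiCl4 (3.5 equiv), CH2Cl2, −20 → 0 °C; then 1 M HCl
Reagents that add atoms: dichloromethyl methyl ether, COC(Cl)Cl; water, O
Why: Rieche formylation (electrophilic aromatic substitution by TiCl4-activated dichloromethyl methyl ether) at the only unsubstituted ring carbon, ortho to a titanium phenoxide; it is preferred to Vilsmeier conditions, which could turn the 2-hydroxyaryl alkyl ketone into a chromone; no stereocentre is formed.

**Compound list**

1 | 4-hydroxy-2,6-dimethoxybenzaldehyde | O=Cc1c(OC)cc(O)cc1OC | starting material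
2 | 5,7-dimethoxy-2-phenyl-4H-1,3,2-benzodioxaborine-6-carbaldehyde (benzodioxaborin) | O=Cc1c(OC)cc2OB(c3ccccc3)OCc2c1OC | intermediate
3 | 4-hydroxy-3-(hydroxymethyl)-2,6-dimethoxybenzaldehyde (salicyl alcohol) | O=Cc1c(OC)cc(O)c(CO)c1OC | intermediate
4 | (1R,5R)-(+)-α-pinene [(1R,5R)-2,6,6-trimethylbicyclo[3.1.1]hept-2-ene] | CC1=CC[C@@H]2C[C@H]1C2(C)C | starting material
5 | 2,6-dimethoxy-3-methylidene-4-oxocyclohexa-1,5-diene-1-carbaldehyde (o-quinone methide) | O=CC1=C(OC)C(=C)C(=O)C=C1OC | intermediate
6 | pinane-fused chroman: (1S,2R,3S,5R)-pinane whose C2–O and C3–CH2 (cis, both anti to the CMe2 bridge) are joined to C4 and C3 of 2,6-dimethoxybenzaldehyde | O=Cc1c(OC)cc2c(c1OC)C[C@@H]1C[C@@H]3C[C@@H](C3(C)C)[C@]1(C)O2 | intermediate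
7 | bornane-fused benzoxepine aldehyde: (1R,2S,4R,6S)-1,7,7-trimethylbicyclo[2.2.1]heptane whose 2-endo-O and 6-endo-CH2 are joined to C4 and C3 of 2,6-dimethoxybenzaldehyde | O=Cc1c(OC)cc2c(c1OC)C[C@@H]1C[C@@H]3C[C@H](O2)[C@@]1(C)C3(C)C | intermediate
8 | carbinol: 7 with CH(OH)CH2CH(CH3)2 in place of CHO (both epimers at the carbinol carbon) | CC(C)CC(O)c1c(OC)cc2c(c1OC)C[C@@H]1C[C@@H]3C[C@H](O2)[C@@]1(C)C3(C)C | intermediate
9 | ketone: 7 with C(=O)CH2CH(CH3)2 in place of CHO | CC(C)CC(=O)c1c(OC)cc2c(c1OC)C[C@@H]1C[C@@H]3C[C@H](O2)[C@@]1(C)C3(C)C | intermediate
10 | bis-phenol: 9 with both OMe groups as OH | CC(C)CC(=O)c1c(O)cc2c(c1O)C[C@@H]1C[C@@H]3C[C@H](O2)[C@@]1(C)C3(C)C | intermediate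
11 | CNP0246493.1: 10 with CHO on the ring carbon between the free OH and the ring oxygen | CC(C)CC(=O)c1c(O)c(C=O)c2c(c1O)C[C@@H]1C[C@@H]3C[C@H](O2)[C@@]1(C)C3(C)C | target

Total step count: 6. Longest linear sequence: 6 steps (1 → 11).

**Steps most likely to fail**

Step 2 (Proposed new method). The acid may isomerise or oligomerise α-pinene, and 5 may condense with the electron-rich ring of 3 faster than it alkylates the alkene. The 2-pinanyl cation may also lose a proton after cyclobutane fragmentation and end as monocyclic p-menthadienes instead of shifting. The fallback sets out from 3 and comes back at 7, and separates C–C bond formation from ionisation. Salicyl alcohol 3 is heated with 4 (10 equiv) without acid in o-xylene at 150 °C in a sealed vessel. Thermal dehydration to 5 and hetero-Diels–Alder addition to α-pinene, a known reaction type, should give chroman 6, which is now isolated and purified. Pure 6, free of pinene, is then treated with dry HCl or catalytic TfOH in CH2Cl2 at −40 to 0 °C. These are the classical conditions under which 2-pinanyl cations rearrange to bornyl derivatives, and the tethered phenol should give 7. No compound outside the list is made.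

Step 1. The electron-rich ring may over-react with formaldehyde to diarylmethanes, the formyl group of 1 may compete as the aldehyde partner, and the boronate exchange may be incomplete. The fallback sets out from 1 and comes back at 3. Mannich aminomethylation of 1 with dimethyl(methylidene)ammonium iodide (CH2Cl2, rt) should give 3-[(dimethylamino)methyl]-4-hydroxy-2,6-dimethoxybenzaldehyde F1. N-Methylation with MeI (acetone, rt) gives (3-formyl-6-hydroxy-2,4-dimethoxyphenyl)methyl-trimethylammonium iodide F2. NaHCO3 in MeCN–H2O at 40 °C then expels trimethylamine to give 5, which adds water to give 3.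

Step 5. The Lewis acid may ionise the bornyl aryl ether, with ring opening or skeletal change, or the reaction may stall after the first demethylation because the boron chelate ties up the carbonyl group. The fallback sets out from 9 and comes back at 10, and moves the cleavage from Lewis-acid activation of oxygen to nucleophilic dealkylation. NaSEt (6 equiv) in DMF at 130 °C should attack both methyl carbons by SN2; both ethers are ortho to the ketone, so the phenoxides are good leaving groups. The secondary, neopentyl-type bornyl C–O bond cannot react by SN2 and no cation is generated; acidification on work-up gives 10. No compound outside the list is made.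

**Further compounds**

F0 | step 2 | none | none
F1 | step 1 | 3-[(dimethylamino)methyl]-4-hydroxy-2,6-dimethoxybenzaldehyde | O=Cc1c(OC)cc(O)c(CN(C)C)c1OC
F2 | step 1 | (3-formyl-6-hydroxy-2,4-dimethoxyphenyl)methyl-trimethylammonium iodide | C[N+](C)(C)Cc1c(O)cc(OC)c(C=O)c1OC.[I-]
F0 | step 5 | none | none
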